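## Structural features

The target is a 2H-chromen-6-ol: benzene ring A is fused to pyran ring B through C4a and C8a, the free hydroxyl sits on C6 (para to the ring oxygen O1), and ring B holds a styrenyl C3=C4 double bond. C2 is the only stereocentre; it is a quaternary carbon bound to O1, to the vinylic C3, to a methyl group and to C1' of a sixteen-carbon side chain, and it has the S configuration. The side chain runs C1'H2–C2'H2–C3'H=C4'(CH3)–C5'H2–C6'H2 and ends in a 2,6,6-trimethylcyclohex-1-enyl ring (ring C); the C3'=C4' alkene is E and trisubstituted, the ring alkene is tetrasubstituted, and together they form a 1,5-diene. No stereocentre stands next to C2, so its configuration must come from a reagent or catalyst. The fragile points are the tertiary allylic aryl ether bond C2–O1 (ionisation or electrocyclic opening of the chromene would racemise C2), the electron-rich para-alkoxyphenol (easily oxidised to a quinone), and the 1,5-diene, which cyclises under protic acid. The real difficulty is to make the oxygen-bearing quaternary centre as one enantiomer and to close ring B without C2 ever becoming planar, which excludes the usual propargyl ether and quinone methide routes to chromenes. The key step uses the para relation of O1 (on C8a) to the C6 hydroxyl together with the ortho placement of C4 on C4a: such an aryl ether is the dienone–phenol isomer of a cyclohexa-2,5-dienone whose spiro carbon (the future C8a) holds both O1 and C4, so ring A can be traced back to a plain 4-substituted phenol.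

## Logic of the disconnections

19 to 18. The C4–C4a bond is cut and C4 is re-attached to C8a, which de-aromatises ring A and contracts ring B to a 2,5-dihydrofuran. The reason is that O1, C2, C3 and C4 are then already a ring, so no C–O bond has to be made at C2 and no ortho-oxygenated arene is needed. The gain is a symmetrical dienone in which C2 is a spectator. The forward step must move carbon and not oxygen, and must leave the C2–O1 bond and the 1,5-diene alone.

18 to 17. The O1–C(spiro) bond is cut, returning the arene as a 4-substituted phenol with a Z-allylic tertiary alcohol. The reason is that a phenol is made electrophilic at its para carbon by two-electron oxidation. The gain is an aromatic, unprotected precursor. The forward step needs the Z geometry, so that the hydroxyl reaches the para carbon, and an oxidant that picks the phenol over three other alkenes.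

17 to 16 to 14 + 15. The Z alkene is taken back to an alkyne and the C4–aryl bond is cut. The reason is that an sp–sp2 coupling joins the simplest possible arene, 15, to a fragment, 14, that holds the stereocentre and the whole side chain. The gain is convergence with no protecting group. The coupling must tolerate a free phenol and a tertiary alcohol, and the reduction must stop at the Z alkene and spare the tri- and tetrasubstituted alkenes.

14 to 12 to 11. The two alkyne carbons are traced to C1 and C2 of 12 by adding back two HCl, and 12 comes from 11 by exchange of OH for Cl. The C3–O bond of the epoxide is the later C2–O1 bond of 19. The reason is that an enantiopure tertiary propargylic alcohol is hard to reach by addition to a ketone. The gain is that the stereochemical problem becomes the epoxidation of an allylic alcohol. The forward base must eliminate and not substitute, and must never break the C3–O bond.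

11 to 10. Both C–O bonds of the epoxide are cut. The reason is that the allylic hydroxyl directs a tartrate-controlled oxygen transfer. The gain is an achiral C20 alcohol. The forward step must select one alkene face and only the allylic alkene out of three.

10 to 8 to 4 + 7. The C5'–C6' bond (chromene numbering), an sp3–sp3 bond between two allylic carbons, is cut with a sulfonyl group as temporary activator on the ring-side carbon. The reason is that both E alkenes of the chain then come ready-made from 5. The gain is two ten-carbon pieces. The hindered sulfonyl carbanion must be alkylated in the presence of an acetate, and the sulfone must then be removed without moving the ring alkene.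

4 to 2 to 1, and 7 to 6 to 5. Only functional groups change: C–S and C–Br from C–O, C–O from C=O, and a C–H of the terminal E-methyl of 5 to C–O. The reason and gain are commercial starting materials. The allylic oxidation must be selective for the E-methyl of the remote alkene.

## Other disconnections considered

Alternative 1: The cut is the C3=C4 double bond of ring B, with C2 created at the same time from a prochiral carbon. The aryl ether A2 of 3-methylpenta-1,4-dien-3-ol, carrying an ortho vinyl group and a para silyloxy group, would undergo ring-closing metathesis through one of its two enantiotopic vinyl groups under enantiopure Mo(N-2,6-iPr2C6H3)(CHCMe2Ph)(3,3'-di-tert-butyl-5,5',6,6'-tetramethylbiphenyl-2,2'-diolate), giving the 2-methyl-2-vinyl chromene A1.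

- In its favour: ring B and the stereocentre arise together in one catalytic, neutral step; no cation develops near C2 or the diene; and the plan is convergent, since the remaining fourteen carbons are attached afterwards by hydroboration of the vinyl group and an sp3–sp2 cross-coupling, followed by desilylation.
- Against it here: the catalyst must distinguish methyl from vinyl at a fully substituted carbon, a selection that depends closely on catalyst and substrate. A2 is a tertiary, doubly allylic aryl ether that costs several steps and ionises easily. The catalyst needs strict exclusion of air and water, and the vinyl group left in A1 can re-enter metathesis.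
- Comparison: alternative 1 is the better plan in convergence, in setting C2 during ring formation and in avoiding a Lewis acid on the polyene. It is the weaker plan in predictability of the absolute configuration, which the chosen route takes from a tartrate-controlled epoxidation of an E-allylic alcohol. In step economy the two are about equal: two steps follow A1 where none follow the rearrangement, but fewer precede it.

Alternative 2: The cut takes the C2 methyl group back to a cyclopropane methylene. The 2-substituted chromone A4, with the complete side chain and a silyl-protected C6 oxygen, would receive a methylene from the ylide of Me3S(O)I under a chiral LaLi3(biaryldiolate)3-type catalyst, forming C2–CH2 and C3–CH2 in the cis-fused cyclopropane A3. Reductive scission of the C3–CH2 bond would then reveal the methyl group, and carbonyl reduction, dehydration and desilylation would finish the synthesis.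

- In its favour: A4 is flat, robust and easy to assemble, the stereocentre is set catalytically, and no ionisable C–O bond is made at C2.
- Against it here: asymmetric methylene transfer to a β,β-disubstituted vinylogous ester, forming a quaternary centre, lies outside the usual enone scope. The reductive opening must break the exocyclic cyclopropane bond and not the C2–C3 bond, whose cleavage would give an oxygen-stabilised radical. The C4 oxygen must finally be removed through a benzylic cation or an activated ester next to the sensitive C2–O1 bond and the diene.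
- Comparison: alternative 2 is the equal or better plan in that the stereocentre is introduced on a substrate free of fragile groups and no oxidative dearomatisation is needed. The chosen plan is better in that ring B and the C3=C4 alkene appear at the correct oxidation level in the key step itself. Four steps follow A3 and none follow the rearrangement, so step economy favours the chosen plan.

Alternative 3: The cut removes C4. The 2,2-disubstituted benzofuran-3(2H)-one A6, already carrying the methyl group, the complete side chain and the silyl ether, would be treated with Me3SiCHN2 and BF3·OEt2 so that one carbon is inserted between the carbonyl carbon and the aryl carbon. After loss of silicon from carbon this gives the chroman-3-one A5; reduction, elimination toward C4 and desilylation would follow.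

- In its favour: C2 of A6 is the α-carbon of a ketone, so the quaternary centre is open to established asymmetric enolate alkylation. The final elimination can only go toward C4 because C2 is quaternary, and even insertion on the other side of the carbonyl would converge on the same chromene.
- Against it here: the carbonyl of A6 is hindered and deactivated by the ortho ring oxygen, whereas A5 is a more reactive, unconjugated ketone, so further homologation and epoxide formation threaten. A5 enolises toward the benzylic C4 and is air-sensitive.
- Comparison: alternative 3 is the equal of the chosen plan in exposing the 1,5-diene to BF3·OEt2, and the better plan in the ease of setting C2 and in the regiochemical certainty of its last elimination. It is the weaker plan in control of the ring expansion itself and in step economy, with three steps after A5.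

Key step: step 13

Remark: C2 of the target works out as S. Neither the C–O bond nor the C–C bonds at this carbon change from 11 onward, so 11 must be the (2S,3S)-epoxy alcohol, the sense expected from L-(+)-diethyl tartrate on an E-allylic alcohol. Commercial geranyl acetate is taken as the pure 2E isomer.

## Route

Step 1
Reactants: 1 β-cyclocitral (2,6,6-trimethylcyclohex-1-ene-1-carbaldehyde)
Product: 2 β-cyclogeraniol ((2,6,6-trimethylcyclohex-1-en-1-yl)methanol)
Conditions: NaBH4, MeOH, 0 °C
Reagents that add atoms: none
Why: Borohydride 1,2-reduction of a hindered enal that has no epimerisable centre; the tetrasubstituted alkene is not conjugate-reduced under these conditions.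

Step 2
Reactants: 2 β-cyclogeraniol
Product: 4 β-cyclogeranyl phenyl sulfone ([(2,6,6-trimethylcyclohex-1-en-1-yl)methylsulfonyl]benzene), via β-cyclogeranyl bromide 3 (not isolated)
Conditions: PBr3 (0.4 equiv), pyridine (cat.), Et2O, −10 °C; cold NaHCO3 wash, solvent exchange; PhSO2Na, DMF, rt
Reagents that add atoms: sodium benzenesulfinate [Na+].[O-]S(=O)c1ccccc1; phosphorus tribromide BrP(Br)Br (bromine of 3 only)
Why: Bromination of a primary allylic alcohol followed by SN2 S-alkylation of the sulfinate in DMF; the labile allylic bromide is used at once and not stored.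

Step 3
Reactants: 5 geranyl acetate ((2E)-3,7-dimethylocta-2,6-dien-1-yl acetate)
Product: 6 (2E,6E)-8-hydroxy-3,7-dimethylocta-2,6-dien-1-yl acetate
Conditions: SeO2 (10 mol%), t-BuOOH (70% aq.), salicylic acid (cat.), CH2Cl2, rt
Reagents that add atoms: tert-butyl hydroperoxide CC(C)(C)OO (oxygen source, passed on by catalytic selenium dioxide O=[Se]=O)
Why: SeO2/t-BuOOH allylic oxidation (ene reaction, then [2,3]-shift) hydroxylates the E-methyl of the remote, more electron-rich trisubstituted alkene; the 2,3-alkene is deactivated by its allylic acetate.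

Step 4
Reactants: 6 (2E,6E)-8-hydroxy-3,7-dimethylocta-2,6-dien-1-yl acetate
Product: 7 (2E,6E)-8-bromo-3,7-dimethylocta-2,6-dien-1-yl acetate
Conditions: CBr4, PPh3, CH2Cl2, 0 °C
Reagents that add atoms: carbon tetrabromide BrC(Br)(Br)Br
Why: Appel bromination of a primary allylic alcohol under neutral conditions; the acetate and both alkene geometries are left as they are.

Step 5
Reactants: 4 β-cyclogeranyl phenyl sulfone; 7 (2E,6E)-8-bromo-3,7-dimethylocta-2,6-dien-1-yl acetate
Product: 8 (2E,6E)-3,7-dimethyl-9-(phenylsulfonyl)-9-(2,6,6-trimethylcyclohex-1-en-1-yl)nona-2,6-dien-1-yl acetate (racemic at C9)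
Conditions: 4, n-BuLi (1.05 equiv), THF, −78 °C; then 7, −78 → −30 °C
Reagents that add atoms: none
Why: Biellmann-type coupling: the α-sulfonyl allyl carbanion is alkylated at its sulfur-bearing carbon by the allylic bromide (SN2), and at low temperature this soft carbanion displaces bromide much faster than it attacks an acetate. The new C9 centre is racemic and is removed in step 6.

Step 6
Reactants: 8 (2E,6E)-3,7-dimethyl-9-(phenylsulfonyl)-9-(2,6,6-trimethylcyclohex-1-en-1-yl)nona-2,6-dien-1-yl acetate
Product: 10 (2E,6E)-3,7-dimethyl-9-(2,6,6-trimethylcyclohex-1-en-1-yl)nona-2,6-dien-1-ol, via C20 dienyl acetate 9 (not isolated)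
Conditions: Na/Hg (6% Na), Na2HPO4, THF–MeOH, −20 °C; then K2CO3, MeOH, rt
Reagents that add atoms: none
Why: Reductive desulfonylation by electron transfer: the sulfone radical anion loses benzenesulfinate and the resulting allyl anion should be protonated at its less substituted, exocyclic carbon, which keeps the tetrasubstituted ring alkene in place. Carbonate methanolysis then frees the primary alcohol in the same flask.

Step 7
Reactants: 10 (2E,6E)-3,7-dimethyl-9-(2,6,6-trimethylcyclohex-1-en-1-yl)nona-2,6-dien-1-ol
Product: 11 [(2S,3S)-3-methyl-3-[(3E)-4-methyl-6-(2,6,6-trimethylcyclohex-1-en-1-yl)hex-3-en-1-yl]oxiran-2-yl]methanol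
Conditions: Ti(OiPr)4 (10 mol%), L-(+)-diethyl tartrate (12 mol%), t-BuOOH (anhydrous, 2 equiv), 4 Å MS, CH2Cl2, −20 °C
Reagents that add atoms: tert-butyl hydroperoxide CC(C)(C)OO
Why: Sharpless asymmetric epoxidation: only the alkene of the titanium-bound allylic alcohol is epoxidised, and the L-(+)-tartrate ligand selects the face that gives the (2S,3S)-epoxide, as it does with geraniol. This sets the carbon that becomes C2 of the chromene.

Step 8
Reactants: 11 [(2S,3S)-3-methyl-3-[(3E)-4-methyl-6-(2,6,6-trimethylcyclohex-1-en-1-yl)hex-3-en-1-yl]oxiran-2-yl]methanol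
Product: 12 (2R,3S)-2-(chloromethyl)-3-methyl-3-[(3E)-4-methyl-6-(2,6,6-trimethylcyclohex-1-en-1-yl)hex-3-en-1-yl]oxirane
Conditions: PPh3, CCl4, NaHCO3, reflux
Reagents that add atoms: carbon tetrachloride ClC(Cl)(Cl)Cl
Why: Appel chlorination by SN2 at the primary carbon; bicarbonate protects the trisubstituted epoxide from acid opening and neither epoxide carbon takes part (the C2 descriptor changes only because chlorine outranks oxygen).

Step 9
Reactants: 12 (2R,3S)-2-(chloromethyl)-3-methyl-3-[(3E)-4-methyl-6-(2,6,6-trimethylcyclohex-1-en-1-yl)hex-3-en-1-yl]oxirane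
Product: 14 (3S,6E)-3,7-dimethyl-9-(2,6,6-trimethylcyclohex-1-en-1-yl)non-6-en-1-yn-3-ol, via chlorovinyl carbinol 13 (not isolated)
Conditions: n-BuLi (3.3 equiv), THF, −78 → −30 °C; NH4Cl (aq)
Reagents that add atoms: none
Why: Base-induced double elimination of a 2,3-epoxy chloride: deprotonation at C1 opens the epoxide by β-elimination to the chlorovinyl alkoxide, which loses HCl to give the acetylide. The C3–O bond is never broken, so the S centre is carried over unchanged.

Step 10
Reactants: 14 (3S,6E)-3,7-dimethyl-9-(2,6,6-trimethylcyclohex-1-en-1-yl)non-6-en-1-yn-3-ol; 15 4-iodophenol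
Product: 16 4-[(3S,6E)-3-hydroxy-3,7-dimethyl-9-(2,6,6-trimethylcyclohex-1-en-1-yl)non-6-en-1-yn-1-yl]phenol
Conditions: Pd(PPh3)2Cl2 (2 mol%), CuI (4 mol%), Et3N, THF, rt, degassed
Reagents that add atoms: none
Why: Sonogashira coupling of a terminal alkyne with an aryl iodide; the free phenol and the tertiary alcohol are tolerated, and exclusion of oxygen suppresses alkyne homocoupling.

Step 11
Reactants: 16 4-[(3S,6E)-3-hydroxy-3,7-dimethyl-9-(2,6,6-trimethylcyclohex-1-en-1-yl)non-6-en-1-yn-1-yl]phenol
Product: 17 4-[(1Z,3S,6E)-3-hydroxy-3,7-dimethyl-9-(2,6,6-trimethylcyclohex-1-en-1-yl)nona-1,6-dien-1-yl]phenol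
Conditions: H2 (1 atm), Pd/CaCO3 poisoned with Pb(OAc)2 (Lindlar catalyst), quinoline, EtOAc, rt, stopped after 1 equiv H2
Reagents that add atoms: none
Why: Lindlar semihydrogenation adds H2 syn to the alkyne and gives the Z alkene; tri- and tetrasubstituted alkenes are not reduced on the poisoned catalyst. The acid-sensitive product is handled in base-washed glassware and used directly.

Step 12
Reactants: 17 4-[(1Z,3S,6E)-3-hydroxy-3,7-dimethyl-9-(2,6,6-trimethylcyclohex-1-en-1-yl)nona-1,6-dien-1-yl]phenol
Product: 18 (2S)-2-methyl-2-[(3E)-4-methyl-6-(2,6,6-trimethylcyclohex-1-en-1-yl)hex-3-en-1-yl]-1-oxaspiro[4.5]deca-3,6,9-trien-8-one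
Conditions: PhI(OAc)2 (1.05 equiv), CF3CH2OH–CH2Cl2, −20 °C; Na2S2O3/NaHCO3 (aq)
Reagents that add atoms: none
Why: Oxidative dearomatisation of a 4-substituted phenol by a trivalent iodine reagent: ligand exchange at iodine, then loss of PhI as the tethered tertiary hydroxyl attacks the para carbon in a 5-exo closure that only the Z alkene allows. The weakly nucleophilic fluoro alcohol does not compete; the spiro carbon is not stereogenic and C2 is untouched.

Step 13
Reactants: 18 (2S)-2-methyl-2-[(3E)-4-methyl-6-(2,6,6-trimethylcyclohex-1-en-1-yl)hex-3-en-1-yl]-1-oxaspiro[4.5]deca-3,6,9-trien-8-one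
Product: 19 (2S)-2-methyl-2-[(3E)-4-methyl-6-(2,6,6-trimethylcyclohex-1-en-1-yl)hex-3-en-1-yl]-2H-chromen-6-ol (CNP0157994.1)
Conditions: BF3·OEt2 (1.5 equiv), 2,6-di-tert-butyl-4-methylpyridine (1.5 equiv), CH2Cl2, −78 → −40 °C; Et3N, then NaHCO3 (aq) at −40 °C
Reagents that add atoms: none
Why: BF3 binds the dienone oxygen, the most Lewis-basic site of 18, and places positive charge on the two equivalent ring carbons that flank the spiro carbon. The vinylic C4 then shifts from the spiro carbon to one of them through a bridged transition state and forms the C4–C4a bond. The cation left at C8a is an oxocarbenium ion stabilised by O1, and loss of the C4a proton to the hindered pyridine re-aromatises ring A to the boron-bound phenolate, which the bicarbonate work-up frees. The closest known reaction type is the acid-promoted dienone–phenol rearrangement of 1-oxaspiro[4.5]deca-6,9-dien-8-ones to chroman-6-ols, and an sp2 carbon is generally a better migrating group than the sp3 carbon of that case. Ring B is formed by ring expansion of the 2,5-dihydrofuran through this 1,2-shift, not by an exo or endo cyclisation. No stereocentre is created: the spiro carbon of the symmetrical dienone is not stereogenic, either flanking carbon gives the same product, and C2 stays S because neither C2–O1 nor C2–C3 is broken. The step needs carbon to migrate in preference to oxygen, which is secured because only carbon migration leaves the O1-stabilised cation and so places the hydroxyl para to O1. It also needs activation of the dienone in preference to ionisation of the tertiary allylic C2–O1 bond or protonation of the 1,5-diene, which is secured by an aprotic Lewis acid at low temperature together with a proton scavenger too hindered to bind boron.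

## Compound list

1 | β-cyclocitral (2,6,6-trimethylcyclohex-1-ene-1-carbaldehyde) | CC1=C(C=O)C(C)(C)CCC1 | starting material
2 | β-cyclogeraniol ((2,6,6-trimethylcyclohex-1-en-1-yl)methanol) | CC1=C(CO)C(C)(C)CCC1 | intermediate
3 | β-cyclogeranyl bromide (2-(bromomethyl)-1,3,3-trimethylcyclohex-1-ene) | CC1=C(CBr)C(C)(C)CCC1 | intermediate (not isolated)
4 | β-cyclogeranyl phenyl sulfone ([(2,6,6-trimethylcyclohex-1-en-1-yl)methylsulfonyl]benzene) | CC1=C(CS(=O)(=O)c2ccccc2)C(C)(C)CCC1 | intermediate
5 | geranyl acetate ((2E)-3,7-dimethylocta-2,6-dien-1-yl acetate) | CC(=O)OC/C=C(\C)CCC=C(C)C | starting material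
6 | (2E,6E)-8-hydroxy-3,7-dimethylocta-2,6-dien-1-yl acetate | CC(=O)OC/C=C(\C)CC/C=C(\C)CO | intermediate
7 | (2E,6E)-8-bromo-3,7-dimethylocta-2,6-dien-1-yl acetate | CC(=O)OC/C=C(\C)CC/C=C(\C)CBr | intermediate
8 | (2E,6E)-3,7-dimethyl-9-(phenylsulfonyl)-9-(2,6,6-trimethylcyclohex-1-en-1-yl)nona-2,6-dien-1-yl acetate (racemic at C9) | CC1=C(C(C/C(C)=C/CC/C(C)=C/COC(C)=O)S(=O)(=O)c2ccccc2)C(C)(C)CCC1 | intermediate
9 | (2E,6E)-3,7-dimethyl-9-(2,6,6-trimethylcyclohex-1-en-1-yl)nona-2,6-dien-1-yl acetate | CC1=C(CC/C(C)=C/CC/C(C)=C/COC(C)=O)C(C)(C)CCC1 | intermediate (not isolated)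
10 | (2E,6E)-3,7-dimethyl-9-(2,6,6-trimethylcyclohex-1-en-1-yl)nona-2,6-dien-1-ol | CC1=C(CC/C(C)=C/CC/C(C)=C/CO)C(C)(C)CCC1 | intermediate
11 | [(2S,3S)-3-methyl-3-[(3E)-4-methyl-6-(2,6,6-trimethylcyclohex-1-en-1-yl)hex-3-en-1-yl]oxiran-2-yl]methanol | CC1=C(CC/C(C)=C/CC[C@]2(C)O[C@H]2CO)C(C)(C)CCC1 | intermediate
12 | (2R,3S)-2-(chloromethyl)-3-methyl-3-[(3E)-4-methyl-6-(2,6,6-trimethylcyclohex-1-en-1-yl)hex-3-en-1-yl]oxirane | CC1=C(CC/C(C)=C/CC[C@]2(C)O[C@H]2CCl)C(C)(C)CCC1 | intermediate
13 | (1E,3S,6E)-1-chloro-3,7-dimethyl-9-(2,6,6-trimethylcyclohex-1-en-1-yl)nona-1,6-dien-3-ol (lithium alkoxide in the flask; E drawn for the chloroalkene, either geometry eliminates to 14) | CC1=C(CC/C(C)=C/CC[C@](C)(O)/C=C/Cl)C(C)(C)CCC1 | intermediate (not isolated)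
14 | (3S,6E)-3,7-dimethyl-9-(2,6,6-trimethylcyclohex-1-en-1-yl)non-6-en-1-yn-3-ol | CC1=C(CC/C(C)=C/CC[C@](C)(O)C#C)C(C)(C)CCC1 | intermediate
15 | 4-iodophenol | Oc1ccc(I)cc1 | starting material
16 | 4-[(3S,6E)-3-hydroxy-3,7-dimethyl-9-(2,6,6-trimethylcyclohex-1-en-1-yl)non-6-en-1-yn-1-yl]phenol | CC1=C(CC/C(C)=C/CC[C@](C)(O)C#Cc2ccc(O)cc2)C(C)(C)CCC1 | intermediate
17 | 4-[(1Z,3S,6E)-3-hydroxy-3,7-dimethyl-9-(2,6,6-trimethylcyclohex-1-en-1-yl)nona-1,6-dien-1-yl]phenol | CC1=C(CC/C(C)=C/CC[C@](C)(O)/C=C\c2ccc(O)cc2)C(C)(C)CCC1 | intermediate
18 | (2S)-2-methyl-2-[(3E)-4-methyl-6-(2,6,6-trimethylcyclohex-1-en-1-yl)hex-3-en-1-yl]-1-oxaspiro[4.5]deca-3,6,9-trien-8-one | CC1=C(CC/C(C)=C/CC[C@@]2(C)C=CC3(C=CC(=O)C=C3)O2)C(C)(C)CCC1 | intermediate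
19 | (2S)-2-methyl-2-[(3E)-4-methyl-6-(2,6,6-trimethylcyclohex-1-en-1-yl)hex-3-en-1-yl]-2H-chromen-6-ol | CC1=C(CC/C(C)=C/CC[C@@]2(C)C=Cc3cc(O)ccc3O2)C(C)(C)CCC1 | target

## Step count and least certain steps

Total: 13 steps. Longest linear sequence: 11 steps (from 1 through steps 1, 2, 5–13, or equally from 5 through steps 3–13).

**Step 13 (key step).**
- What may go wrong: heterolysis of the tertiary allylic C2–O1 bond, in 18 or in 19 while it is still bound to boron, competing with the 1,2-shift. This would erode the configuration at C2 or end in elimination. A second hazard is proton-initiated cyclisation of the side-chain 1,5-diene.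
- Why: a cation at C2 would be tertiary and allylic, and the rearrangement releases one proton per molecule.
- Fallback (sets out from 14, comes back at 19): ring B is closed by C–O cross-coupling instead of a shift. 4-Bromo-3-iodophenol is silylated (TBSCl, imidazole) to tert-butyl(4-bromo-3-iodophenoxy)dimethylsilane F1. Sonogashira coupling of 14 at the iodide of F1 gives the bromoaryl alkynol F2. Semihydrogenation over the lead-poisoned palladium catalyst gives the Z-alkenyl aryl bromide F3. Palladium-catalysed intramolecular etherification of the tertiary alcohol with the aryl bromide (Pd(OAc)2, 2-(di-tert-butylphosphino)-1,1'-binaphthyl, Cs2CO3, toluene, 80 °C) gives the silyl-protected chromene F4 with the C2–O bond untouched. Bu4NF in THF then gives 19.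

**Step 12.**
- What may go wrong: capture of the oxidised phenol by solvent or acetate at the far end of the styrenyl system, or Z-to-E isomerisation, in place of closure by the hindered tertiary hydroxyl.
- Why: the cation formed on oxidation is delocalised through the Z alkene to the carbon next to C2.
- Fallback (sets out from 16, comes back at 19): dearomatisation and ring expansion are run in the saturated series, where both are established, and the C3=C4 alkene is introduced last. Diimide (2-nitrobenzenesulfonyl hydrazide, Et3N, CH2Cl2, rt) saturates the alkyne of 16 selectively to the saturated hydroxy phenol F5. PhI(OAc)2 in CF3CH2OH gives the saturated spiroether dienone F6. BF3·OEt2 at low temperature induces the alkyl shift to the chroman-6-ol F7. Acetylation (Ac2O, pyridine) gives the chromanyl acetate F8. Dehydrogenation with DDQ in refluxing benzene gives the chromenyl acetate F9, and K2CO3 in MeOH then gives 19.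

**Step 6.**
- What may go wrong: protonation of the intermediate allyl anion at the ring carbon, which would move the double bond out of the ring, or incomplete reduction of the hindered sulfone.
- Why: the allyl anion has two termini, and the sulfonyl-bearing carbon sits next to a gem-dimethyl group.
- Fallback (sets out from 6, comes back at 9): the sulfone is avoided altogether. MnO2 oxidises 6 to the enal F10, and Wittig methylenation (Ph3PCH3Br, KN(SiMe3)2, THF) gives the triene acetate F11. 9-BBN hydroborates only the terminal vinyl group to the alkylborane F12. F12 is coupled in the same flask (PdCl2[1,1'-bis(diphenylphosphino)ferrocene], K3PO4 aq., DMF, 50 °C) with the enol triflate F13, made from 2,2,6-trimethylcyclohexanone with LiN(iPr)2 and PhNTf2. This B-alkyl Suzuki coupling gives 9, which is methanolysed as in step 6.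

**Step 11.**
- What may go wrong: over-reduction of the styrenyl alkene or Z/E isomerisation on the catalyst, and ionisation of the acid-sensitive tertiary allylic alcohol during handling.
- Why: the aryl-conjugated alkene is still a good substrate for palladium, and the hydroxyl is both allylic and vinylogously benzylic to a para-hydroxyaryl group.
- Fallback (sets out from 14, comes back at 17): the Z geometry is set by a directed hydrometalation instead. Hydroxyl-directed trans-hydroalumination of 14 with NaAlH2(OCH2CH2OCH3)2 followed by iodinolysis gives the (Z)-iodoalkenyl carbinol F14. Suzuki coupling with 4-hydroxyphenylboronic acid (Pd(PPh3)4, Na2CO3 aq., DME) proceeds with retention of geometry and gives 17.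

## Further compounds

F1 | step 13 | tert-butyl(4-bromo-3-iodophenoxy)dimethylsilane | CC(C)(C)[Si](C)(C)Oc1ccc(Br)c(I)c1
F2 | step 13 | (3S,6E)-1-[2-bromo-5-(tert-butyldimethylsilyloxy)phenyl]-3,7-dimethyl-9-(2,6,6-trimethylcyclohex-1-en-1-yl)non-6-en-1-yn-3-ol | CC1=C(CC/C(C)=C/CC[C@](C)(O)C#Cc2cc(O[Si](C)(C)C(C)(C)C)ccc2Br)C(C)(C)CCC1
F3 | step 13 | (1Z,3S,6E)-1-[2-bromo-5-(tert-butyldimethylsilyloxy)phenyl]-3,7-dimethyl-9-(2,6,6-trimethylcyclohex-1-en-1-yl)nona-1,6-dien-3-ol | CC1=C(CC/C(C)=C/CC[C@](C)(O)/C=C\c2cc(O[Si](C)(C)C(C)(C)C)ccc2Br)C(C)(C)CCC1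
F4 | step 13 | tert-butyldimethyl{[(2S)-2-methyl-2-[(3E)-4-methyl-6-(2,6,6-trimethylcyclohex-1-en-1-yl)hex-3-en-1-yl]-2H-chromen-6-yl]oxy}silane | CC1=C(CC/C(C)=C/CC[C@@]2(C)C=Cc3cc(O[Si](C)(C)C(C)(C)C)ccc3O2)C(C)(C)CCC1
F5 | step 12 | 4-[(3S,6E)-3-hydroxy-3,7-dimethyl-9-(2,6,6-trimethylcyclohex-1-en-1-yl)non-6-en-1-yl]phenol | CC1=C(CC/C(C)=C/CC[C@](C)(O)CCc2ccc(O)cc2)C(C)(C)CCC1
F6 | step 12 | (2S)-2-methyl-2-[(3E)-4-methyl-6-(2,6,6-trimethylcyclohex-1-en-1-yl)hex-3-en-1-yl]-1-oxaspiro[4.5]deca-6,9-dien-8-one | CC1=C(CC/C(C)=C/CC[C@@]2(C)CCC3(C=CC(=O)C=C3)O2)C(C)(C)CCC1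
F7 | step 12 | (2S)-2-methyl-2-[(3E)-4-methyl-6-(2,6,6-trimethylcyclohex-1-en-1-yl)hex-3-en-1-yl]chroman-6-ol | CC1=C(CC/C(C)=C/CC[C@@]2(C)CCc3cc(O)ccc3O2)C(C)(C)CCC1
F8 | step 12 | (2S)-2-methyl-2-[(3E)-4-methyl-6-(2,6,6-trimethylcyclohex-1-en-1-yl)hex-3-en-1-yl]chroman-6-yl acetate | CC1=C(CC/C(C)=C/CC[C@@]2(C)CCc3cc(OC(C)=O)ccc3O2)C(C)(C)CCC1
F9 | step 12 | (2S)-2-methyl-2-[(3E)-4-methyl-6-(2,6,6-trimethylcyclohex-1-en-1-yl)hex-3-en-1-yl]-2H-chromen-6-yl acetate | CC1=C(CC/C(C)=C/CC[C@@]2(C)C=Cc3cc(OC(C)=O)ccc3O2)C(C)(C)CCC1
F10 | step 6 | (2E,6E)-3,7-dimethyl-8-oxoocta-2,6-dien-1-yl acetate | CC(=O)OC/C=C(\C)CC/C=C(\C)C=O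
F11 | step 6 | (2E,6E)-3,7-dimethylnona-2,6,8-trien-1-yl acetate | CC(=O)OC/C=C(\C)CC/C=C(\C)C=C
F12 | step 6 | (2E,6E)-9-(9-borabicyclo[3.3.1]nonan-9-yl)-3,7-dimethylnona-2,6-dien-1-yl acetate | CC(=O)OC/C=C(\C)CC/C=C(\C)CCB1C2CCCC1CCC2
F13 | step 6 | 2,6,6-trimethylcyclohex-1-en-1-yl trifluoromethanesulfonate | CC1=C(OS(=O)(=O)C(F)(F)F)C(C)(C)CCC1
F14 | step 11 | (1Z,3S,6E)-1-iodo-3,7-dimethyl-9-(2,6,6-trimethylcyclohex-1-en-1-yl)nona-1,6-dien-3-ol | CC1=C(CC/C(C)=C/CC[C@](C)(O)/C=C\I)C(C)(C)CCC1
A1 | alternative 1 | (2S)-6-(tert-butyldimethylsilyloxy)-2-ethenyl-2-methyl-2H-chromene | C=C[C@@]1(C)C=Cc2cc(O[Si](C)(C)C(C)(C)C)ccc2O1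
A2 | alternative 1 | tert-butyl{3-ethenyl-4-[(3-methylpenta-1,4-dien-3-yl)oxy]phenoxy}dimethylsilane | C=Cc1cc(O[Si](C)(C)C(C)(C)C)ccc1OC(C)(C=C)C=C
A3 | alternative 2 | cis-fused 1a,7a-dihydrocyclopropa[b]chromen-7(1H)-one with the side chain on the oxygen-bearing ring-fusion carbon and a triisopropylsilyloxy group para to the ring oxygen | CC1=C(CC/C(C)=C/CC[C@@]23C[C@@H]2C(=O)c2cc(O[Si](C(C)C)(C(C)C)C(C)C)ccc2O3)C(C)(C)CCC1
A4 | alternative 2 | 2-[(3E)-4-methyl-6-(2,6,6-trimethylcyclohex-1-en-1-yl)hex-3-en-1-yl]-6-(triisopropylsilyloxy)-4H-chromen-4-one | CC1=C(CC/C(C)=C/CCc2cc(=O)c3cc(O[Si](C(C)C)(C(C)C)C(C)C)ccc3o2)C(C)(C)CCC1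
A5 | alternative 3 | (2S)-2-methyl-2-[(3E)-4-methyl-6-(2,6,6-trimethylcyclohex-1-en-1-yl)hex-3-en-1-yl]-6-(triisopropylsilyloxy)chroman-3-one | CC1=C(CC/C(C)=C/CC[C@@]2(C)C(=O)Cc3cc(O[Si](C(C)C)(C(C)C)C(C)C)ccc3O2)C(C)(C)CCC1
A6 | alternative 3 | (2S)-2-methyl-2-[(3E)-4-methyl-6-(2,6,6-trimethylcyclohex-1-en-1-yl)hex-3-en-1-yl]-5-(triisopropylsilyloxy)-1-benzofuran-3(2H)-one | CC1=C(CC/C(C)=C/CC[C@]2(C)Oc3ccc(O[Si](C(C)C)(C(C)C)C(C)C)cc3C2=O)C(C)(C)CCC1
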